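**Retrosynthetic overview**
1. Target ⇒ bis-TBS butenolide 22 ⇒ α-hydroxy ketone 20 (butenolide ring closed last with the ketene ylide Ph3P=C=C=O).
2. Key bond C9–C11: 20 ⇒ C9 enol triflate 15 + cyclopropanol 18, used as the homoenolate (β-carbanion) of the C13 ketone; C9 and C11 are both normally electrophilic carbons.
3. 15 ⇒ 2,6-diketone 11: SmI2 sets 2α-OH and 6α-OH, methylation of the C19 ester enolate sets C4, and the Δ8 enol triflate comes from regioselective conjugate reduction of an ene-dione.
4. Ene-dione 5 ⇒ 2,6-dimethyl-1,4-benzoquinone 3 (ring B, bought) + silyloxy dienoate 2; one enantioselective Diels–Alder reaction forms ring A and sets C10, then C5 is epimerised to the trans ring fusion.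
5. Ring order: ring B (quinone) → ring A ([4+2]) → C9 side chain (homoenolate coupling) → butenolide.

Assumption and notation: the R-configured oxazaborolidinium catalyst is taken to give the 10S adduct drawn (if the opposite sense is found, the S-catalyst is used with nothing else changed); labdane numbering is used for all bicyclic compounds (ring A = C1–C5 and C10, ring B = C5–C10, C17 = methyl on C8, C18/C19 = α/β substituent on C4, C20 = methyl on C10, side chain C11–C16), β = the face of the C10 methyl, α = the opposite face.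

**Step 1**
Reactants: 1 methyl (2E)-4-oxopent-2-enoate
Product: 2 methyl (2E)-4-[(triisopropylsilyl)oxy]penta-2,4-dienoate
Conditions: TIPSOTf, Et3N, CH2Cl2, 0 °C
Reagents that add atoms: triisopropylsilyl trifluoromethanesulfonate, CC(C)[Si](OS(=O)(=O)C(F)(F)F)(C(C)C)C(C)C
Why: Soft enolisation (silyl triflate plus amine) of the only enolisable position, the methyl ketone, gives the 2-silyloxy diene (silyl dienol ether formation) and leaves the E enoate untouched.

**Step 2**
Reactants: 2 methyl (2E)-4-[(triisopropylsilyl)oxy]penta-2,4-dienoate; 3 2,6-dimethyl-1,4-benzoquinone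
Product: 5 trans-fused ene-dione ester, via cis-fused Diels–Alder adduct 4 (not isolated)
Conditions: (R)-3,3-diphenyl-1-(2-methylphenyl)tetrahydro-1H,3H-pyrrolo[1,2-c][1,3,2]oxazaborole·HNTf2 (20 mol%), CH2Cl2, −78 → −40 °C; then DBU (0.5 equiv), rt
Reagents that add atoms: none
Why: Oxazaborolidinium-catalysed enantioselective Diels–Alder reaction in which the catalyst binds the quinone carbonyl flanked by two C–H groups, so the nucleophilic CH2 terminus of the 2-silyloxy diene attacks the methyl-bearing β-carbon from the unshielded face (sets C10 as 10β-Me and the C1–C10/C4–C5 regiochemistry), after which DBU epimerises C5, α to the C6 ketone, from the cis adduct to the more stable trans-fused 5α-H isomer with the ester equatorial.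

**Step 3**
Reactants: 5 trans-fused ene-dione ester
Product: 7 C9 enol triflate ketone, via lithium C9 enolate 6 (not isolated)
Conditions: LiBH(s-Bu)3 (1.0 equiv), THF, −78 °C; then N-(5-chloropyridin-2-yl)triflimide (Comins' reagent), −78 → −20 °C
Reagents that add atoms: N-(5-chloropyridin-2-yl)-1,1,1-trifluoro-N-(trifluoromethylsulfonyl)methanesulfonamide, Clc1ccc(N(S(=O)(=O)C(F)(F)F)S(=O)(=O)C(F)(F)F)nc1
Why: Conjugate (1,4) hydride reduction of the ene-dione, in which the bulky borohydride adds to the unsubstituted C7 and not to the methyl-bearing C8, gives only the C9 enolate, and O-triflation (Comins triflation) fixes it as the Δ8 enol triflate while the silyl enol ether and ester are inert.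

**Step 4**
Reactants: 7 C9 enol triflate ketone
Product: 11 C4-methylated 2,6-diketone triflate, via dilithium bis-enolate 8 (not isolated), via C4-methylated lithium dienolate 9 (not isolated), via C4-methylated silyl enol ether 10 (not isolated)
Conditions: LiN(i-Pr)2 (2.3 equiv), DMPU, THF, −78 °C; MeI (1.1 equiv), −78 °C; AcOH; then 48% aq. HF, MeCN, 0 °C
Reagents that add atoms: iodomethane, CI
Why: Dianion alkylation in which the first equivalent of amide removes the doubly activated C7–H (masking the C6 ketone as its dienolate) and the second forms the more reactive C4 ester enolate, which takes MeI from the α face anti to the axial 10β-methyl (sets C4 as 4α-Me, 4β-CO2Me, the usual outcome for C4 ester enolates of 10-methyldecalins), after which the acid quench reprotonates C7 and aqueous HF hydrolyses the silyl enol ether to the C2 ketone.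

**Step 5**
Reactants: 11 C4-methylated 2,6-diketone triflate
Product: 12 2α,6α-diol ester
Conditions: SmI2 (8 equiv), H2O (100 equiv), THF, 0 °C → rt
Reagents that add atoms: none
Why: Single-electron (ketyl) reduction with SmI2–H2O behaves like a dissolving-metal reduction and gives the thermodynamically preferred equatorial alcohols at both ketones (sets 2α-OH and 6α-OH, where hydride reagents would attack the open α face and give the axial β-alcohols), under amine-free and HMPA-free conditions in which the enol triflate and the hindered ester are expected to survive.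

**Step 6**
Reactants: 12 2α,6α-diol ester
Product: 13 2α,6α,19-triol
Conditions: i-Bu2AlH (6 equiv), CH2Cl2, −78 → 0 °C; aq. potassium sodium tartrate
Reagents that add atoms: none
Why: Ester reduction with the electrophilic hydride i-Bu2AlH converts the axial C19 ester to the primary alcohol without S–O cleavage of the enol triflate.

**Step 7**
Reactants: 13 2α,6α,19-triol
Product: 14 2α,19-bis-TBS ether
Conditions: TBSCl (2.3 equiv), imidazole, DMF, 0 °C → rt
Reagents that add atoms: tert-butyl(chloro)dimethylsilane, CC(C)(C)[Si](C)(C)Cl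
Why: Sterically controlled silylation in which the primary C19 and the unhindered equatorial C2 hydroxyls react, whereas the 6α-OH, flanked by C5 and the quaternary C4, stays free.

**Step 8**
Reactants: 14 2α,19-bis-TBS ether
Product: 15 6α-acetate enol triflate
Conditions: Ac2O, Et3N, 4-(dimethylamino)pyridine (cat.), CH2Cl2, rt
Reagents that add atoms: acetic anhydride, CC(=O)OC(C)=O
Why: Nucleophile-catalysed acylation (DMAP acyl transfer) of the single remaining, hindered 6α-hydroxyl.

**Step 9**
Reactants: 16 methyl glycolate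
Product: 17 methyl 2-[(triethylsilyl)oxy]acetate
Conditions: TESCl, imidazole, CH2Cl2, 0 °C
Reagents that add atoms: chlorotriethylsilane, CC[Si](Cl)(CC)CC
Why: Standard silylation of a primary alcohol, with TES chosen because mild acid removes it later without touching TBS ethers.

**Step 10**
Reactants: 17 methyl 2-[(triethylsilyl)oxy]acetate
Product: 18 1-{[(triethylsilyl)oxy]methyl}cyclopropan-1-ol
Conditions: EtMgBr (2.5 equiv), Ti(OiPr)4 (20 mol%), THF, 0 °C → rt; aq. NH4Cl
Reagents that add atoms: ethylmagnesium bromide, CC[Mg]Br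
Why: Kulinkovich cyclopropanation, in which the titanacyclopropane formed from EtMgBr and Ti(OiPr)4 acts as a 1,2-dicarbanion towards the ester and delivers the 1-substituted cyclopropanol, α-silyloxy esters being suitable substrates.

**Step 11** (key step)
Reactants: 15 6α-acetate enol triflate; 18 1-{[(triethylsilyl)oxy]methyl}cyclopropan-1-ol
Product: 20 16-hydroxy-13-ketone, via silyloxy ketone 19 (not isolated)
Conditions: Pd(OAc)2 (10 mol%), 2-dicyclohexylphosphino-2',4',6'-triisopropylbiphenyl (20 mol%), Cs2CO3 (2 equiv), toluene, 80 °C; then AcOH/THF/H2O (3:1:1), rt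
Reagents that add atoms: none
Why: Proposed new method: palladium-catalysed ring-opening cross-coupling of a cyclopropanol used as a ketone homoenolate (oxidative addition of zerovalent palladium into the enol triflate, exchange to the palladium cyclopropoxide, strain-driven β-carbon elimination to the β-palladated ketone, reductive elimination) joins C9, a former carbonyl carbon, to C11, the β-carbon of the C13 ketone, the closest known reactions being the same coupling of cyclopropanols with aryl halides and its intramolecular version with alkenyl triflates, no stereocentre is formed, and the dilute acid then removes only the TES group.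

**Step 12**
Reactants: 20 16-hydroxy-13-ketone
Product: 22 bis-TBS butenolide, via acyl ylide ester 21 (not isolated)
Conditions: Ph3P=C=C=O (1.3 equiv), toluene, 90 °C
Reagents that add atoms: (triphenylphosphoranylidene)ketene, O=C=C=P(c1ccccc1)(c1ccccc1)c1ccccc1
Why: Bestmann butenolide synthesis, in which the hydroxyl adds to the ketene ylide to give an acyl-stabilised phosphorane that closes by intramolecular Wittig olefination onto the adjacent ketone and forms the C13=C14 bond of the 4-substituted furan-2(5H)-one.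

**Step 13**
Reactants: 22 bis-TBS butenolide
Product: 23 6α-acetoxy-2α,19-dihydroxylabda-8,13-dien-15,16-olide
Conditions: HF·pyridine, pyridine, THF, 0 °C → rt
Reagents that add atoms: none
Why: Fluoride-mediated desilylation under buffered, mildly acidic conditions removes both TBS ethers while the hindered acetate, the butenolide and the tetrasubstituted alkene are stable.

**Compound list**
1 | methyl (2E)-4-oxopent-2-enoate | CC(=O)/C=C/C(=O)OC | starting material
2 | methyl (2E)-4-[(triisopropylsilyl)oxy]penta-2,4-dienoate | C=C(O[Si](C(C)C)(C(C)C)C(C)C)/C=C/C(=O)OC | intermediate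
3 | 2,6-dimethyl-1,4-benzoquinone | CC1=CC(=O)C=C(C)C1=O | starting material
4 | cis-fused Diels–Alder adduct: 2-(triisopropylsilyloxy)-Δ2 enol ether, 4α-CO2Me (4β-H), 5β-H, 10β-Me, 8-methyl-7-ene-6,9-dione | O=C1C=C(C)C(=O)[C@@]2(C)CC(O[Si](C(C)C)(C(C)C)C(C)C)=C[C@@H](C(=O)OC)[C@@H]12 | intermediate
5 | trans-fused ene-dione ester: as 4 but 5α-H (4α-CO2Me equatorial, 10β-Me) | O=C1C=C(C)C(=O)[C@@]2(C)CC(O[Si](C(C)C)(C(C)C)C(C)C)=C[C@@H](C(=O)OC)[C@H]12 | intermediate
6 | lithium C9 enolate: 9-lithiooxy-Δ8, 6-ketone, otherwise as 5 | O=C1CC(C)=C(O[Li])[C@@]2(C)CC(O[Si](C(C)C)(C(C)C)C(C)C)=C[C@@H](C(=O)OC)[C@H]12 | intermediate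
7 | C9 enol triflate ketone: 9-(trifluoromethylsulfonyloxy)-Δ8, 6-ketone, 2-silyloxy-Δ2, 4α-CO2Me (4β-H), 5α-H, 10β-Me | O=C1CC(C)=C(OS(=O)(=O)C(F)(F)F)[C@@]2(C)CC(O[Si](C(C)C)(C(C)C)C(C)C)=C[C@@H](C(=O)OC)[C@H]12 | intermediate
8 | dilithium bis-enolate of 7: C6 dienolate (6-OLi, Δ6, Δ8) and C4=C19 ester enolate | [Li]OC1=CC(C)=C(OS(=O)(=O)C(F)(F)F)[C@@]2(C)CC(O[Si](C(C)C)(C(C)C)C(C)C)=CC(=C(OC)O[Li])[C@H]12 | intermediate
9 | C4-methylated lithium dienolate: 4α-Me, 4β-CO2Me, 6-OLi, Δ6, Δ8 | [Li]OC1=CC(C)=C(OS(=O)(=O)C(F)(F)F)[C@@]2(C)CC(O[Si](C(C)C)(C(C)C)C(C)C)=C[C@](C)(C(=O)OC)[C@H]12 | intermediate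
10 | C4-methylated silyl enol ether: 7 with 4α-Me and 4β-CO2Me (C19 ester axial) | O=C1CC(C)=C(OS(=O)(=O)C(F)(F)F)[C@@]2(C)CC(O[Si](C(C)C)(C(C)C)C(C)C)=C[C@](C)(C(=O)OC)[C@H]12 | intermediate
11 | C4-methylated 2,6-diketone triflate: methyl 4α,8,10β-trimethyl-2,6-dioxo-9-(triflyloxy)-5α-decal-8-ene-4β-carboxylate | O=C1CC(C)=C(OS(=O)(=O)C(F)(F)F)[C@@]2(C)CC(=O)C[C@](C)(C(=O)OC)[C@H]12 | intermediate
12 | 2α,6α-diol ester: 11 with 2α-OH and 6α-OH (both equatorial) | O[C@H]1CC(C)=C(OS(=O)(=O)C(F)(F)F)[C@@]2(C)C[C@@H](O)C[C@](C)(C(=O)OC)[C@H]12 | intermediate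
13 | 2α,6α,19-triol: 4α-Me, 4β-CH2OH, 9-triflyloxy-Δ8 | O[C@H]1CC(C)=C(OS(=O)(=O)C(F)(F)F)[C@@]2(C)C[C@@H](O)C[C@](C)(CO)[C@H]12 | intermediate
14 | 2α,19-bis-TBS ether of 13, 6α-OH free | O[C@H]1CC(C)=C(OS(=O)(=O)C(F)(F)F)[C@@]2(C)C[C@@H](O[Si](C)(C)C(C)(C)C)C[C@](C)(CO[Si](C)(C)C(C)(C)C)[C@H]12 | intermediate
15 | 6α-acetate enol triflate: 6α-OAc derivative of 14 | CC(=O)O[C@H]1CC(C)=C(OS(=O)(=O)C(F)(F)F)[C@@]2(C)C[C@@H](O[Si](C)(C)C(C)(C)C)C[C@](C)(CO[Si](C)(C)C(C)(C)C)[C@H]12 | intermediate
16 | methyl glycolate | COC(=O)CO | starting material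
17 | methyl 2-[(triethylsilyl)oxy]acetate | COC(=O)CO[Si](CC)(CC)CC | intermediate
18 | 1-{[(triethylsilyl)oxy]methyl}cyclopropan-1-ol | CC[Si](CC)(CC)OCC1(O)CC1 | intermediate
19 | silyloxy ketone: C9–CH2CH2–C(=O)–CH2OTES side chain on the 6α-OAc, 2α,19-bis-OTBS, Δ8 decalin | CC(=O)O[C@H]1CC(C)=C(CCC(=O)CO[Si](CC)(CC)CC)[C@@]2(C)C[C@@H](O[Si](C)(C)C(C)(C)C)C[C@](C)(CO[Si](C)(C)C(C)(C)C)[C@H]12 | intermediate
20 | 16-hydroxy-13-ketone: C9–CH2CH2–C(=O)–CH2OH side chain, otherwise as 19 | CC(=O)O[C@H]1CC(C)=C(CCC(=O)CO)[C@@]2(C)C[C@@H](O[Si](C)(C)C(C)(C)C)C[C@](C)(CO[Si](C)(C)C(C)(C)C)[C@H]12 | intermediate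
21 | acyl ylide ester: 16-O-[(triphenylphosphoranylidene)acetyl] derivative of 20 | CC(=O)O[C@H]1CC(C)=C(CCC(=O)COC(=O)C=P(c3ccccc3)(c3ccccc3)c3ccccc3)[C@@]2(C)C[C@@H](O[Si](C)(C)C(C)(C)C)C[C@](C)(CO[Si](C)(C)C(C)(C)C)[C@H]12 | intermediate
22 | bis-TBS butenolide: 2α,19-bis-O-TBS ether of the target | CC(=O)O[C@H]1CC(C)=C(CCC2=CC(=O)OC2)[C@@]2(C)C[C@@H](O[Si](C)(C)C(C)(C)C)C[C@](C)(CO[Si](C)(C)C(C)(C)C)[C@H]12 | intermediate
23 | (2R,4S,5R,6S,10S)-6α-acetoxy-2α,19-dihydroxylabda-8,13-dien-15,16-olide | CC(=O)O[C@H]1CC(C)=C(CCC2=CC(=O)OC2)[C@@]2(C)C[C@@H](O)C[C@](C)(CO)[C@H]12 | target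

**Totals**
Total step count: 13. Longest linear sequence: 11 (steps 1–8 and 11–13; steps 9–10 make the cyclopropanol).

**The three steps most likely to fail**

Step 11 (homoenolate coupling). The palladium homoenolate can undergo β-hydride elimination (giving a vinyl ketone and the reduced alkene), and the fully substituted triflate next to the quaternary C10 is slow to couple. The fallback sets out from 15 and comes back at 20. A B-alkyl Suzuki–Miyaura coupling of 15 with the borane made from acrolein diethyl acetal and 9-BBN-H (PdCl2(dppf), K3PO4, DMF/THF/H2O, 60 °C) gives the C13 diethyl acetal F1. Pyridinium p-toluenesulfonate in wet acetone gives the C13 aldehyde F2. Carbene-catalysed hydroxymethylation of F2 with paraformaldehyde (3-benzyl-5-(2-hydroxyethyl)-4-methylthiazolium chloride, i-Pr2NEt, THF, 60 °C; the Breslow intermediate is an acyl anion that adds to formaldehyde and forms C13–C16) gives 20.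

Step 5 (SmI2 reduction beside the enol triflate). The triflate may suffer S–O cleavage or the reduction may stall. The fallback sets out from 5 and comes back at 12, postponing the triflation. Conjugate reduction of 5 as in step 3, with trapping by TIPSOTf in place of Comins' reagent, gives the bis(silyl enol ether) ketone F3. Dianion methylation as in step 4 gives the C4-methylated bis(silyl enol ether) F4. Brief treatment with cold dilute HF hydrolyses only the unhindered ring A enol ether and gives the 2,6-diketone C9 silyl enol ether F5. SmI2–H2O–Et3N at full strength gives the 2α,6α-diol C9 silyl enol ether F6. Bu4NF followed by Comins' reagent triflates the liberated enolate and gives 12.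

Step 4 (dianion methylation). Risks are C-methylation of the ketone dienolate at C7, incomplete second deprotonation and attack of the amide on the triflate. The fallback sets out from 7 and comes back at 11. TBSOTf/Et3N converts the C6 ketone into the C6 silyl dienol ether F7 (6-OTBS, Δ6, Δ8), which leaves the ester C4–H as the only acidic site. LiN(i-Pr)2 (1.1 equiv) and MeI give the C4-methylated silyl dienol ether F8. Aqueous HF in MeCN cleaves both silyl enol ethers and gives 11.

**Further compounds**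
F1 | step 11 | C13 diethyl acetal: C9–CH2CH2–CH(OEt)2 side chain on the 6α-OAc, 2α,19-bis-OTBS, Δ8 decalin | CC(=O)O[C@H]1CC(C)=C(CCC(OCC)OCC)[C@@]2(C)C[C@@H](O[Si](C)(C)C(C)(C)C)C[C@](C)(CO[Si](C)(C)C(C)(C)C)[C@H]12
F2 | step 11 | C13 aldehyde: C9–CH2CH2–CHO side chain, otherwise as F1 | CC(=O)O[C@H]1CC(C)=C(CCC=O)[C@@]2(C)C[C@@H](O[Si](C)(C)C(C)(C)C)C[C@](C)(CO[Si](C)(C)C(C)(C)C)[C@H]12
F3 | step 5 | bis(silyl enol ether) ketone: 2- and 9-triisopropylsilyloxy, Δ2 and Δ8, 6-ketone, 4α-CO2Me (4β-H), 5α-H | O=C1CC(C)=C(O[Si](C(C)C)(C(C)C)C(C)C)[C@@]2(C)CC(O[Si](C(C)C)(C(C)C)C(C)C)=C[C@@H](C(=O)OC)[C@H]12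
F4 | step 5 | C4-methylated bis(silyl enol ether): F3 with 4α-Me and 4β-CO2Me | O=C1CC(C)=C(O[Si](C(C)C)(C(C)C)C(C)C)[C@@]2(C)CC(O[Si](C(C)C)(C(C)C)C(C)C)=C[C@](C)(C(=O)OC)[C@H]12
F5 | step 5 | 2,6-diketone C9 silyl enol ether: 4α-Me, 4β-CO2Me, 9-triisopropylsilyloxy-Δ8 | O=C1CC(C)=C(O[Si](C(C)C)(C(C)C)C(C)C)[C@@]2(C)CC(=O)C[C@](C)(C(=O)OC)[C@H]12
F6 | step 5 | 2α,6α-diol C9 silyl enol ether: F5 with 2α-OH and 6α-OH | O[C@H]1CC(C)=C(O[Si](C(C)C)(C(C)C)C(C)C)[C@@]2(C)C[C@@H](O)C[C@](C)(C(=O)OC)[C@H]12
F7 | step 4 | C6 silyl dienol ether: 7 with 6-OTBS, Δ6 and Δ8 | CC(C)(C)[Si](C)(C)OC1=CC(C)=C(OS(=O)(=O)C(F)(F)F)[C@@]2(C)CC(O[Si](C(C)C)(C(C)C)C(C)C)=C[C@@H](C(=O)OC)[C@H]12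
F8 | step 4 | C4-methylated silyl dienol ether: F7 with 4α-Me and 4β-CO2Me | CC(C)(C)[Si](C)(C)OC1=CC(C)=C(OS(=O)(=O)C(F)(F)F)[C@@]2(C)CC(O[Si](C(C)C)(C(C)C)C(C)C)=C[C@](C)(C(=O)OC)[C@H]12
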